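The constants used here were set for the occasion; the result is computed.

I decided to treat this flask as a race for the starting material between the reagent and the dormant form, and to build that race up one process at a time.

starting material 2.0 M; reagent in the second phase 1.20 equiv; time 12 min; volume of the second phase over the first 1.0

- the target and product in the second phase together standing at 12 min, as a percentage of the starting material charged
- the change that raises the amount of target and product in the second phase together at 12 min, in percent of the starting material charged most ("none" if none brings more than 2 percentage points) (green / violet / ochre / none)
- amount of target and product in the second phase together at 12 min, in percent of the starting material charged, after ochre

- green: doubling the transfer coefficient of step 3, all else as stated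
- violet: doubling the amount of reagent in the second phase, all else as stated
- ochre: doubling the transfer coefficient of step 1, all else as stated

- percentages count the starting material that a species holds: one side product counts as two
- target is meant together with its product in the second phase
- in the second phase: reagent in the second phase, product in the second phase; everything else is in the first
- charges count per volume of the first phase; a concentration in a rate is the amount of a species over the volume of its own phase; every rate counts per litre of the first phase
- run time (flask): 12 min

    reagent in the reaction phase ⇌ reagent in the second phase, rate k1*([reagent in the reaction phase] - [reagent in the second phase]/K1) per volume of the first phase (K1 = 16, k1 = 0.0077 s⁻¹)
    starting material + target → side product (k2 = 0.0092 M⁻¹ s⁻¹)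
    target ⇌ product in the second phase, rate k3*([target] - [product in the second phase]/K3) per volume of the first phase (K3 = 29, k3 = 0.014 s⁻¹)
    starting material ⇌ dormant form (K4 = 20, k4 = 0.0030 s⁻¹)
    target → decomposed product (k5 = 0.0030 s⁻¹)
    starting material + reagent in the reaction phase → target (k6 = 0.0044 M⁻¹ s⁻¹)

I began with the main step. Had the reagent merely shared itself between the phases by its partition ratio, [reagent in the reaction phase] would have stood at 0.141 M, and this pseudo-first-order step would have converted 36.1% by the asked time. Then I added the dormant form. Its forward constant 0.0030 s⁻¹ is larger than the main step's 6.21 × 10⁻⁴ s⁻¹, so I let that forward rate set the drain, which leaves a remainder of 0.115, and the main step's part fell to 18.3%.

Next came supply. The charged starting material consumes reagent at 1.14 times the transfer coefficient, a ratio I called the consumption number, so I held the reagent at its steady level between transfer and consumption and integrated over the drain. The capture share S came to 11.6%: the fraction of the charged starting material that becomes target before the drain takes it, equal to the supply ratio (transfer coefficient times partition level, over drain constant times charge, here 0.181) times the natural logarithm of one plus the consumption number over one plus the consumption number times the remainder.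

Last came survival: target escapes by transfer against decomposition and side reaction, and with starting material taken at 1.00 M it survives with 0.534. In powers of ten I added −0.936 and −0.272, which gave 6.18%. Violet multiplies S by 2, giving 12.4%; green gives 8.06%; ochre gives 7.52%. So I chose violet.

The forecast gave 5.7%, lower than my figure, with violet as best and 7.4% after ochre, on the ground that “Doubling the reagent charge nearly doubles its reaction-phase level”. The simulation gave 4.98%, chose violet with a gain of 4.2 percentage points against 1 point for green and 1.1 points for ochre, and gave 6.13% after ochre.

Simulation over reckoning was 0.806 on this flask. The neighbouring flask charges 1.2 M of starting material, with equivalents and time held. Its supply ratio stays 0.181, the consumption number falls to 0.686, and S falls to 8.08%. Survival rises to 0.622, so the reckoning gives 5.02%, and 4.05% after multiplying by that ratio. The simulation of the neighbouring flask gave 3.92%.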